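The route rests on making the lactone O–C8 bond and the ring bond C9–C10 in one operation (germacrane numbering). The target's five-membered lactone carbon C8 sits beside the ring CH2 C9, which is bonded to C10 of the (Z)-C10=C1 alkene; a vinyl group (C8=C9) and an alkyne (C10≡C1) map onto these four atoms. A cationic monovalent gold catalyst activates the alkyne of an open-chain tert-butyl ester, C9 attacks C10 and the ester carbonyl oxygen closes onto C8: the ten-membered carbocycle, the trans-fused γ-lactone, the C8 stereocentre and the (Z)-alkene form together. The precursor is a linear 1,9-enyne from an indium Barbier union of two fragments.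

Key step: step 17

Remark (numbering used below): ring carbons C1–C10, methyl C14 on C10, methyl C15 on C4, C11(=C13H2)–C12(=O) on C7, lactone oxygen on C8, ester oxygen on C5, hydroxyl on C6; all reagents named are taken as commercially available.

Step 1
Reactants: 1 but-2-yn-1-ol
Product: 3 (Z)-3-iodobut-2-en-1-ol, via cyclic alkenylalanate 2 (not isolated)
Conditions: NaAlH2(OCH2CH2OMe)2, THF, 0 → 23 °C; then I2, THF, −78 → 0 °C
Reagents that add atoms: iodine, [I][I]
Why: Hydroxyl-directed trans-hydroalumination of the propargylic alcohol puts aluminium on C3 and hydrogen on C2, and iodinolysis with retention should give the iodide with iodine cis to CH2OH.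

Step 2
Reactants: 3 (Z)-3-iodobut-2-en-1-ol
Product: 4 (Z)-1-bromo-3-iodobut-2-ene
Conditions: CBr4, PPh3, CH2Cl2, 0 °C
Reagents that add atoms: carbon tetrabromide, BrC(Br)(Br)Br
Why: Appel bromination of a primary allylic alcohol proceeds by SN2 displacement and leaves the alkene geometry and the vinyl iodide untouched.

Step 3
Reactants: 4 (Z)-1-bromo-3-iodobut-2-ene; 5 1-propynylmagnesium bromide
Product: 6 (Z)-2-iodohept-2-en-5-yne
Conditions: CuI (10 mol %), THF, 0 → 23 °C
Reagents that add atoms: none
Why: Copper-catalysed alkynylation of a primary allylic bromide should occur at the CH2 terminus (the other allyl terminus is the hindered iodine-bearing carbon) and give the skipped enyne C4=C3–C2–C1≡C10.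

Step 4
Reactants: 7 methyl glycolate
Product: 8 methyl 2-(triethylsilyloxy)acetate
Conditions: Et3SiCl, imidazole, CH2Cl2, 0 → 23 °C
Reagents that add atoms: chlorotriethylsilane, CC[Si](Cl)(CC)CC
Why: Standard silylation of a primary alcohol.

Step 5
Reactants: 8 methyl 2-(triethylsilyloxy)acetate
Product: 9 N-methoxy-N-methyl-2-(triethylsilyloxy)acetamide
Conditions: MeNH(OMe)·HCl, i-PrMgCl, THF, −20 °C
Reagents that add atoms: N,O-dimethylhydroxylamine hydrochloride, CNOC.Cl
Why: Aminolysis of a methyl ester by the magnesium amide of N,O-dimethylhydroxylamine (Weinreb amide synthesis).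

Step 6
Reactants: 6 (Z)-2-iodohept-2-en-5-yne; 9 N-methoxy-N-methyl-2-(triethylsilyloxy)acetamide
Product: 11 (Z)-3-methyl-1-(triethylsilyloxy)oct-3-en-6-yn-2-one, via alkenyllithium 10 (not isolated)
Conditions: t-BuLi (2 equiv), Et2O, −78 °C; then 9, −78 → −40 °C; pH 7 buffer
Reagents that add atoms: none
Why: Iodine–lithium exchange retains the alkene geometry, and Weinreb acylation stops at the ketone through the chelated tetrahedral intermediate, forming the C4–C5 bond with C5 cis to C2.

Step 7
Reactants: 11 (Z)-3-methyl-1-(triethylsilyloxy)oct-3-en-6-yn-2-one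
Product: 12 (2R,3Z)-3-methyl-1-(triethylsilyloxy)oct-3-en-6-yn-2-ol
Conditions: (R)-2-methyl-CBS-oxazaborolidine (0.2 equiv), BH3·SMe2, THF, −30 °C
Reagents that add atoms: none
Why: Corey–Bakshi–Shibata reduction with the α-branched alkenyl group as the large substituent should deliver hydride to the face that gives the (R)-carbinol, which sets C5.

Step 8
Reactants: 13 angelic acid
Product: 14 (Z)-2-methylbut-2-en-1-ol
Conditions: LiAlH4, Et2O, 0 → 23 °C
Reagents that add atoms: none
Why: Hydride reduction of the carboxylic acid to the allylic alcohol without touching the alkene geometry.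

Step 9
Reactants: 14 (Z)-2-methylbut-2-en-1-ol
Product: 15 [(2S,3R)-2,3-dimethyloxiran-2-yl]methanol
Conditions: Ti(Oi-Pr)4 (10 mol %), L-(+)-diethyl tartrate (12 mol %), t-BuOOH, 4 Å MS, CH2Cl2, −20 °C
Reagents that add atoms: tert-butyl hydroperoxide, CC(C)(C)OO
Why: Sharpless asymmetric epoxidation: the L-(+)-tartrate catalyst selects the alkene face that gives the (2S,3R)-epoxide, and the cis relation of CH2OH and the C3 methyl comes from the (Z)-alkene.

Step 10
Reactants: 15 [(2S,3R)-2,3-dimethyloxiran-2-yl]methanol
Product: 16 (2R,3R)-2,3-dimethyloxirane-2-carboxylic acid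
Conditions: RuCl3·H2O (2 mol %), NaIO4, CCl4/MeCN/H2O, 0 → 23 °C
Reagents that add atoms: water, O
Why: Ruthenium tetroxide oxidation of an epoxy alcohol to the epoxy acid leaves both epoxide carbons untouched (the C2 descriptor changes only because of priorities).

Step 11
Reactants: 12 (2R,3Z)-3-methyl-1-(triethylsilyloxy)oct-3-en-6-yn-2-ol; 16 (2R,3R)-2,3-dimethyloxirane-2-carboxylic acid
Product: 17 (2R,3Z)-3-methyl-1-(triethylsilyloxy)oct-3-en-6-yn-2-yl (2R,3R)-2,3-dimethyloxirane-2-carboxylate
Conditions: EDC·HCl, DMAP, CH2Cl2, 0 → 23 °C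
Reagents that add atoms: none
Why: Steglich esterification acylates the C5 hydroxyl with retention, so the side-chain ester is in place before any other free hydroxyl exists.

Step 12
Reactants: 17 (2R,3Z)-3-methyl-1-(triethylsilyloxy)oct-3-en-6-yn-2-yl (2R,3R)-2,3-dimethyloxirane-2-carboxylate
Product: 18 (2R,3Z)-3-methyl-1-oxooct-3-en-6-yn-2-yl (2R,3R)-2,3-dimethyloxirane-2-carboxylate
Conditions: (COCl)2, DMSO, CH2Cl2, −78 → −40 °C; then i-Pr2NEt, −78 °C; used crude
Reagents that add atoms: none
Why: Swern conditions convert a primary triethylsilyl ether directly into the aldehyde (activated DMSO attacks the silyl ether oxygen), so no free primary alcohol is formed to which the ester could migrate, and the cold hindered base limits epimerisation at C5.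

Step 13
Reactants: 19 acrolein; 20 tert-butyl acrylate
Product: 21 tert-butyl 3-hydroxy-2-methylidenepent-4-enoate (racemic)
Conditions: DABCO (0.2 equiv), 1,4-dioxane/H2O, 23 °C, excess 20
Reagents that add atoms: none
Why: Morita–Baylis–Hillman reaction of the acrylate with the aldehyde carbon of acrolein.

Step 14
Reactants: 21 tert-butyl 3-hydroxy-2-methylidenepent-4-enoate
Product: 22 tert-butyl (2Z)-2-(bromomethyl)penta-2,4-dienoate
Conditions: NBS, Me2S, CH2Cl2, 0 → 23 °C
Reagents that add atoms: N-bromosuccinimide, O=C1CCC(=O)N1Br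
Why: Corey–Kim-type bromination with allylic transposition (SN2′) should give the linearly conjugated, thermodynamically preferred (Z)-2-(bromomethyl)dienoate, as is usual for Baylis–Hillman alcohols.

Step 15
Reactants: 18 (2R,3Z)-3-methyl-1-oxooct-3-en-6-yn-2-yl (2R,3R)-2,3-dimethyloxirane-2-carboxylate; 22 tert-butyl (2Z)-2-(bromomethyl)penta-2,4-dienoate
Product: 24 tert-butyl (3R,4S,5R,6Z)-5-{[(2R,3R)-2,3-dimethyloxirane-2-carbonyl]oxy}-3-ethenyl-4-hydroxy-6-methyl-2-methylideneundec-6-en-9-ynoate, via allylindium dibromide 23 (not isolated)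
Conditions: In powder, THF/H2O (1:1), 23 °C
Reagents that add atoms: none
Why: Indium Barbier allylation: 23 should add through its γ-carbon (C7) in a closed chair transition state, the (Z)-geometry giving the syn C6-hydroxyl/C7-vinyl pair, while polar Felkin–Anh control by the C5 acyloxy group sets C6 anti to C5; the neutral medium and the tert-butyl ester keep the C5 ester from migrating and the new hydroxyl from lactonising.

Step 16
Reactants: 24 (the C6 alcohol from step 15)
Product: 25 tert-butyl (3R,4S,5R,6Z)-5-{[(2R,3R)-2,3-dimethyloxirane-2-carbonyl]oxy}-3-ethenyl-6-methyl-2-methylidene-4-(triethylsilyloxy)undec-6-en-9-ynoate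
Conditions: Et3SiCl, imidazole, DMAP (cat.), CH2Cl2, 0 → 23 °C
Reagents that add atoms: chlorotriethylsilane, CC[Si](Cl)(CC)CC
Why: Silylation masks the C6 hydroxyl, which could otherwise add to the gold-activated alkyne through a seven-membered ring in the next step.

Step 17
Reactants: 25 (the open-chain 1,9-enyne tert-butyl ester)
Product: 26 6-O-triethylsilyl ether of the target (ten-membered carbocycle with trans-fused α-methylene-γ-lactone)
Conditions: [(JohnPhos)Au(NCMe)]SbF6 (10 mol %; JohnPhos = (2-biphenylyl)di-tert-butylphosphine), 4 Å MS, CH2Cl2 (0.002 M, slow addition of 25), 23 → 40 °C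
Reagents that add atoms: none
Why: Proposed new method: the cationic monovalent gold centre binds the C1≡C10 alkyne, the terminal vinyl carbon C9 attacks C10 anti to gold (10-endo-dig closure of the carbocycle) while the ester carbonyl oxygen adds to C8 on the opposite face (5-exo-trig closure of the lactone), and loss of isobutene from the tert-butoxy oxocarbenium ion followed by protodeauration at C1 should release 26 and the catalyst. The closest known reactions are gold-catalysed enyne cyclisations terminated by a carboxyl or tert-butyl ester oxygen (shown for five- and six-membered carbocycles) and gold-catalysed macrocyclisations of 1,n-enynes; their combination on a 1,9-enyne is untested. The (Z)-C1=C10 geometry follows from anti carboauration and stereoretentive protodeauration, which place C9 cis to C2, the only arrangement a ten-membered ring accepts. C8 is controlled by C7: with C7–H eclipsing the vinyl group, the C11 ester arm and the C6 arm that carries the alkyne lie on opposite faces, so anti addition gives the trans-fused lactone. The step needs 10-endo attack in preference to 9-exo attack, and reaction of the vinyl group in preference to the C3=C4 alkene and the other oxygen nucleophiles. The 1,4-relation of C3=C4 to the alkyne (only three- or four-membered rings possible), the silyl ether on O6 and high dilution secure the chemoselectivity, whereas the endo preference rests only on the lower strain of the ten-membered ring with an endocyclic cis alkene.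

Step 18
Reactants: 26 6-O-triethylsilyl ether of the target
Product: 27 CNP0108157.1 (target)
Conditions: HF·pyridine, pyridine, THF, 0 °C
Reagents that add atoms: none
Why: Buffered fluoride-mediated desilylation under weakly acidic conditions should free the C6 hydroxyl without migration of the C5 ester, opening of the epoxide or addition to the α-methylene lactone.

Compound list
1 | but-2-yn-1-ol | CC#CCO | starting material
2 | sodium cyclic alkenylalanate from 1 | [Na+].CC1=CCO[Al-]1(OCCOC)OCCOC | intermediate (not isolated)
3 | (Z)-3-iodobut-2-en-1-ol | C/C(I)=C/CO | intermediate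
4 | (Z)-1-bromo-3-iodobut-2-ene | C/C(I)=C/CBr | intermediate
5 | 1-propynylmagnesium bromide | CC#C[Mg]Br | starting material
6 | (Z)-2-iodohept-2-en-5-yne | C/C(I)=C/CC#CC | intermediate
7 | methyl glycolate | COC(=O)CO | starting material
8 | methyl 2-(triethylsilyloxy)acetate | CC[Si](CC)(CC)OCC(=O)OC | intermediate
9 | N-methoxy-N-methyl-2-(triethylsilyloxy)acetamide | CC[Si](CC)(CC)OCC(=O)N(C)OC | intermediate
10 | (E)-hept-2-en-5-yn-2-yllithium | C/C([Li])=C/CC#CC | intermediate (not isolated)
11 | (Z)-3-methyl-1-(triethylsilyloxy)oct-3-en-6-yn-2-one | CC[Si](CC)(CC)OCC(=O)/C(C)=C\CC#CC | intermediate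
12 | (2R,3Z)-3-methyl-1-(triethylsilyloxy)oct-3-en-6-yn-2-ol | CC[Si](CC)(CC)OC[C@H](O)/C(C)=C\CC#CC | intermediate
13 | angelic acid, (Z)-2-methylbut-2-enoic acid | C/C=C(/C)C(=O)O | starting material
14 | (Z)-2-methylbut-2-en-1-ol | C/C=C(/C)CO | intermediate
15 | [(2S,3R)-2,3-dimethyloxiran-2-yl]methanol | OC[C@]1(C)O[C@@H]1C | intermediate
16 | (2R,3R)-2,3-dimethyloxirane-2-carboxylic acid | OC(=O)[C@]1(C)O[C@@H]1C | intermediate
17 | (2R,3Z)-3-methyl-1-(triethylsilyloxy)oct-3-en-6-yn-2-yl (2R,3R)-2,3-dimethyloxirane-2-carboxylate | CC[Si](CC)(CC)OC[C@H](OC(=O)[C@]1(C)O[C@@H]1C)/C(C)=C\CC#CC | intermediate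
18 | (2R,3Z)-3-methyl-1-oxooct-3-en-6-yn-2-yl (2R,3R)-2,3-dimethyloxirane-2-carboxylate | O=C[C@H](OC(=O)[C@]1(C)O[C@@H]1C)/C(C)=C\CC#CC | intermediate
19 | acrolein | C=CC=O | starting material
20 | tert-butyl acrylate | C=CC(=O)OC(C)(C)C | starting material
21 | tert-butyl 3-hydroxy-2-methylidenepent-4-enoate (racemic) | C=CC(O)C(=C)C(=O)OC(C)(C)C | intermediate
22 | tert-butyl (2Z)-2-(bromomethyl)penta-2,4-dienoate | C=C/C=C(\CBr)C(=O)OC(C)(C)C | intermediate
23 | allylindium dibromide from 22 | C=C/C=C(\C[In](Br)Br)C(=O)OC(C)(C)C | intermediate (not isolated)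
24 | tert-butyl (3R,4S,5R,6Z)-5-{[(2R,3R)-2,3-dimethyloxirane-2-carbonyl]oxy}-3-ethenyl-4-hydroxy-6-methyl-2-methylideneundec-6-en-9-ynoate | C=C(C(=O)OC(C)(C)C)[C@@H](C=C)[C@H](O)[C@H](OC(=O)[C@]1(C)O[C@@H]1C)/C(C)=C\CC#CC | intermediate
25 | 4-O-triethylsilyl ether of 24 | C=C(C(=O)OC(C)(C)C)[C@@H](C=C)[C@H](O[Si](CC)(CC)CC)[C@H](OC(=O)[C@]1(C)O[C@@H]1C)/C(C)=C\CC#CC | intermediate
26 | 6-O-triethylsilyl ether of the target | C=C1C(=O)O[C@@H]2C/C(C)=C\C/C=C(/C)[C@@H](OC(=O)[C@]3(C)O[C@@H]3C)[C@@H](O[Si](CC)(CC)CC)[C@@H]12 | intermediate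
27 | CNP0108157.1: 1(10)Z,3Z-germacradien-12,8-olide with 11(13)-methylene, 6-hydroxyl and 5-O-(2R,3R)-2,3-epoxy-2-methylbutanoyl groups | C=C1C(=O)O[C@@H]2C/C(C)=C\C/C=C(/C)[C@@H](OC(=O)[C@]3(C)O[C@@H]3C)[C@@H](O)[C@@H]12 | target

Total step count: 18. Longest linear sequence: 11 steps (steps 1, 2, 3, 6, 7, 11, 12, 15, 16, 17, 18).

Steps most likely to fail

Step 17 (Proposed new method). The medium-ring closure may be too slow, so that alkyne hydration or oligomerisation takes over; attack may go 9-exo instead of 10-endo; or the ester oxygen may add to the wrong face of C8. The fallback sets out from 25 and comes back at 26, closing the two rings one after the other with known reactions. Lindlar semihydrogenation (H2, Pd/CaCO3 poisoned with Pb(OAc)2, quinoline, EtOAc) turns the alkyne of 25 into the (Z)-but-2-enyl ester F1. Iodolactonisation of the tert-butyl ester (I2, MeCN, 0 → 23 °C, equilibrating conditions) closes the same O–C8 bond by 5-exo attack and should give the trans iodomethyl lactone F2. Nickel-catalysed reductive cross-electrophile coupling of the primary iodide with 2-bromopropene (NiI2, 4,4′-di-tert-butyl-2,2′-bipyridine, Mn powder, DMPU) forms C9–C10 and gives the 2-methylallyl lactone F3. Ring-closing metathesis (second-generation Grubbs catalyst, toluene, high dilution, 80 °C) between the 1,1-disubstituted alkene and the (Z)-butenyl group closes C10=C1 with loss of propene; the ten-membered ring should favour the cis alkene, which returns the route to 26.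

Step 15. Facial control at C6 may be poor (chelation competing with Felkin–Anh addition), the allylindium may equilibrate and erode the syn selectivity, the aldehyde may epimerise at C5, or the C5 ester may migrate to the new indium alkoxide. The fallback sets out from 22 and comes back at 24, replacing the in situ organoindium by an isolated, configurationally defined boron reagent. Palladium-catalysed borylation of 22 (B2pin2, Pd2(dba)3, toluene, 50 °C) gives the allylboronate F4. Thermal allylboration of 18 with F4 (toluene, 40–60 °C, no metal salts, no water) passes through a closed six-membered transition state in which the (Z)-reagent gives the syn adduct, and mild aqueous work-up of the borate gives 24.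

Step 6. The alkenyllithium may be quenched by proton transfer from the doubly activated C2 methylene, the (Z)-geometry may be lost, or the skipped enynone may isomerise under base. The fallback sets out from 8 (and 6) and comes back at 11, avoiding any strongly basic organometallic. DIBAL-H reduction of 8 (CH2Cl2, −78 °C) gives 2-(triethylsilyloxy)acetaldehyde F5. Nozaki–Hiyama–Kishi coupling of 6 with F5 (CrCl2, NiCl2 (cat.), DMF, 23 °C) gives the racemic allylic alcohol F6 with retention of alkene geometry. Dess–Martin oxidation buffered with NaHCO3 gives 11, which re-enters the route at the enantioselective reduction of step 7.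

Further compounds
F1 | step 17 | tert-butyl (3R,4S,5R,6Z,9Z)-5-{[(2R,3R)-2,3-dimethyloxirane-2-carbonyl]oxy}-3-ethenyl-6-methyl-2-methylidene-4-(triethylsilyloxy)undeca-6,9-dienoate | C=C(C(=O)OC(C)(C)C)[C@@H](C=C)[C@H](O[Si](CC)(CC)CC)[C@H](OC(=O)[C@]1(C)O[C@@H]1C)/C(C)=C\C/C=C\C
F2 | step 17 | trans-5-(iodomethyl)-3-methylidene-γ-butyrolactone carrying the C6–C1 side chain on C4 | C=C1C(=O)O[C@H](CI)[C@H]1[C@H](O[Si](CC)(CC)CC)[C@H](OC(=O)[C@]2(C)O[C@@H]2C)/C(C)=C\C/C=C\C
F3 | step 17 | trans-5-(2-methylallyl)-3-methylidene-γ-butyrolactone carrying the C6–C1 side chain on C4 | C=C1C(=O)O[C@H](CC(C)=C)[C@H]1[C@H](O[Si](CC)(CC)CC)[C@H](OC(=O)[C@]2(C)O[C@@H]2C)/C(C)=C\C/C=C\C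
F4 | step 15 | tert-butyl (2E)-2-[(4,4,5,5-tetramethyl-1,3,2-dioxaborolan-2-yl)methyl]penta-2,4-dienoate | C=C/C=C(\CB1OC(C)(C)C(C)(C)O1)C(=O)OC(C)(C)C
F5 | step 6 | 2-(triethylsilyloxy)acetaldehyde | CC[Si](CC)(CC)OCC=O
F6 | step 6 | racemic (Z)-3-methyl-1-(triethylsilyloxy)oct-3-en-6-yn-2-ol | CC[Si](CC)(CC)OCC(O)/C(C)=C\CC#CC
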